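## Retrosynthetic overview

1. Target 25 comes from alkene hydrogenation of the methallyl compound 24.
2. 24 comes from a polarity-reversed three-component union: the decalin aldehyde 19 (its CHO carbon becomes C9'), unprotected 2,4-diformylphloroglucinol 20 and methallylsilane 21, through an ortho-quinone methide. This replaces the usual "terpene C1 nucleophile + isovaleraldehyde-derived benzylic cation" coupling, makes the aryl–C9' and C9'–CH2 bonds, and sets C9' by 1,3-allylic strain.
3. 19 comes from keto diol 17 (one-carbon homologation), 17 from dienol 14 (double oxymercuration sets the axial 4-OH), 14 from epoxy enone 10 (one-pot reductive epoxide opening, enone reduction and enolate triflation sets H5 and moves the oxygen from C3 to C1).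
4. 10 comes from ent-α-cyperone 8, made from (S)-carvone 1 and ethyl vinyl ketone 4 by an auxiliary-controlled Robinson annulation that sets C10.
5. Ring order: ring B is bought with carvone, ring A is annulated in steps 2–3, the aromatic ring is bought intact; no protecting groups are used.

Assumption: eudesmane numbering is used for the decalin (C10 angular-methyl carbon, C1 its ring A neighbour, C4 carbinol carbon, C5 ring-fusion CH, C7 side-chain carbon, C9' benzylic carbon); the target is 1R,4R,5S,7S,10R,9'R, an ent-eudesmane, and 20 and 21 are taken as purchasable.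

## Route

Step 1
Reactants: 1 (S)-(+)-carvone
Product: 2 (2S,5S)-2-methyl-5-(prop-1-en-2-yl)cyclohexan-1-one (trans-dihydrocarvone)
Conditions: LiBH(sec-Bu)3 (1.1 equiv), THF, −78 °C; aq NH4Cl
Reagents that add atoms: none
Why: Conjugate hydride reduction (1,4-reduction of an enone) spares the isopropenyl group and the stereocentre that becomes C7; the C2 epimer ratio does not matter because C2 is planarised again in step 2.

Step 2
Reactants: 2 trans-dihydrocarvone; 3 (S)-1-phenylethylamine; 4 pent-1-en-3-one (ethyl vinyl ketone)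
Product: 7 (2R,5S)-2-methyl-2-(3-oxopentyl)-5-(prop-1-en-2-yl)cyclohexan-1-one, via ketimine 5 (not isolated), via alkylated imine 6 (not isolated)
Conditions: 3 (1.05 equiv), TsOH·H2O (1 mol%), toluene, reflux, Dean–Stark; 4 (1.5 equiv), THF, 40 °C, 3 d; 10% aq AcOH, 20 °C
Reagents that add atoms: water, O
Why: d'Angelo Michael addition of a chiral imine through its more substituted secondary enamine tautomer: the (S)-auxiliary steers the enone to the face that gives the R quaternary centre (future C10, methyl syn to the C7 substituent), the mirror image of the established (R)-amine route from (+)-dihydrocarvone to (+)-α-cyperone.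

Step 3
Reactants: 7 diketone
Product: 8 ent-α-cyperone, (4aR,7S)-1,4a-dimethyl-7-(prop-1-en-2-yl)-4,4a,5,6,7,8-hexahydronaphthalen-2(3H)-one
Conditions: NaOMe (0.5 equiv), MeOH, 20 → 60 °C
Reagents that add atoms: none
Why: Intramolecular aldol condensation (second half of the Robinson annulation) closes ring A and touches no stereocentre.

Step 4
Reactants: 8 ent-α-cyperone
Product: 9 ent-eudesma-1,4,11-trien-3-one, (4aR,7S)-1,4a-dimethyl-7-(prop-1-en-2-yl)-5,6,7,8-tetrahydronaphthalen-2(4aH)-one
Conditions: DDQ (1.3 equiv), dioxane, reflux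
Reagents that add atoms: none
Why: DDQ dehydrogenation of a 4-en-3-one through its C2 enol gives the cross-conjugated 1,4-dien-3-one and touches no stereocentre.

Step 5
Reactants: 9 cross-conjugated dienone
Product: 10 ent-1,2-epoxyeudesma-4,11-dien-3-one (oxirane oxygen anti to the C10 methyl)
Conditions: 30% aq H2O2 (3 equiv), NaOH (0.3 equiv), MeOH, 0 °C
Reagents that add atoms: hydrogen peroxide, OO
Why: Weitz–Scheffer nucleophilic epoxidation takes only the less substituted C1=C2 bond of the cross-conjugated dienone, hydroperoxide attacking C1 anti to the axial C10 methyl, so the future C1 oxygen sits on the face opposite that methyl.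

Step 6
Reactants: 10 epoxy enone
Product: 13 trans-fused ent-1-hydroxyeudesma-3,11-dien-3-yl trifluoromethanesulfonate (1-OH axial; 1-OH anti and H5 anti to the C10 methyl), via alkoxy enone 11 (not isolated), via dilithium enolate 12 (not isolated)
Conditions: Li (8 equiv), NH3(l)–THF, t-BuOH (2.0 equiv), −78 → −33 °C; isoprene; NH3 evaporated; PhNTf2 (1.2 equiv), THF, −78 → 0 °C; aq NH4Cl
Reagents that add atoms: N-phenylbis(trifluoromethanesulfonimide), O=S(=O)(N(c1ccccc1)S(=O)(=O)C(F)(F)F)C(F)(F)F
Why: Dissolving-metal reduction: two electrons cleave the C2–O bond of the α,β-epoxy ketone (11 after protonation at C2), two more reduce the enone with axial protonation at C5 anti to the C10 methyl (trans-decalin, as in Birch reductions of 4-en-3-ones), and the regiodefined C3–C4 enolate 12 is O-triflated by PhNTf2 faster than the hindered alkoxides (reductive enolate triflation).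

Step 7
Reactants: 13 hydroxy enol triflate
Product: 14 trans-fused ent-eudesma-3,11-dien-1-ol (1-OH axial and anti to the C10 methyl)
Conditions: Pd(OAc)2 (5 mol%), PPh3 (10 mol%), n-Bu3N (3 equiv), HCO2H (2 equiv), DMF, 60 °C
Reagents that add atoms: none
Why: Palladium-catalysed formate reduction of an enol triflate (oxidative addition, formate exchange, decarboxylation, reductive elimination) replaces OTf by H without shifting the C3=C4 bond.

Step 8
Reactants: 14 dienol
Product: 16 ent-eudesmane-1,4,11-triol (1-OH axial anti to the C10 methyl; 4-OH axial syn to the C10 methyl; 4-methyl equatorial), via bis-organomercurial 15 (not isolated)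
Conditions: Hg(OAc)2 (2.5 equiv), THF–H2O (1:1), 20 °C; 3 M NaOH, NaBH4, 0 °C
Reagents that add atoms: water, O
Why: Markovnikov oxymercuration–demercuration hydrates both alkenes at their tertiary carbons; on ring A the mercurinium ion forms on the face anti to the C10 methyl (the face of the 1-OH) and water opens it trans-diaxially at C4, which sets the axial 4-OH syn to the C10 methyl.

Step 9
Reactants: 16 triol
Product: 17 4,11-dihydroxy-ent-eudesman-1-one (C4, C5, C7, C10 as in the target)
Conditions: Dess–Martin periodinane (1.5 equiv), CH2Cl2, 20 °C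
Reagents that add atoms: none
Why: Dess–Martin oxidation acts only on the secondary alcohol; the two tertiary alcohols cannot be oxidised and no remaining stereocentre is touched.

Step 10
Reactants: 17 keto diol
Product: 18 1-(methoxymethylidene)-ent-eudesmane-4,11-diol (E/Z mixture)
Conditions: MeOCH2PPh3Cl (5 equiv), KOt-Bu (4.8 equiv), THF, 0 → 50 °C
Reagents that add atoms: (methoxymethyl)triphenylphosphonium chloride, COC[P+](c1ccccc1)(c1ccccc1)c1ccccc1.[Cl-]
Why: Wittig methoxymethylenation of the ketone (the excess ylide also covers the two tertiary alkoxides); the enol ether geometry is irrelevant.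

Step 11
Reactants: 18 enol ether
Product: 19 4,11-dihydroxy-ent-eudesmane-1-carbaldehyde (formyl equatorial; H1 anti to the C10 methyl)
Conditions: 0.5 M aq HCl–THF (1:3), 20 °C; K2CO3 (0.5 equiv), MeOH, 20 °C
Reagents that add atoms: water, O
Why: Acid hydrolysis of the enol ether followed by base equilibration of the enolisable aldehyde puts the formyl group equatorial with H1 anti to the C10 methyl, which sets C1 under thermodynamic control.

Step 12
Reactants: 19 decalin aldehyde; 20 2,4,6-trihydroxybenzene-1,3-dicarbaldehyde (2,4-diformylphloroglucinol); 21 trimethyl(2-methylallyl)silane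
Product: 24 (9'R)-methallyl compound (the target with CH2C(CH3)=CH2 in place of isobutyl), via quinone methide 22 (not isolated), via silylmethyl chroman 23 (not isolated)
Conditions: 20 (1.2 equiv), 21 (8 equiv), piperidine (0.2 equiv), AcOH (0.2 equiv), MeCN, 50 °C; n-Bu4NF (5 equiv), THF, 0 °C; aq NH4Cl
Reagents that add atoms: none
Why: Proposed new method: amine-catalysed Knoevenagel-type condensation of the acidic phloroglucinol C–H with 19 gives the ortho-quinone methide 22 (the species that far less nucleophilic terpene alkenes trap in biomimetic euglobal-type three-component couplings), the allylsilane adds in an inverse-demand hetero-Diels–Alder sense with C9' bonding to its CH2 terminus, and fluoride then expels the electron-poor phenoxide from the β-silyl ether 23 (Peterson-type elimination; closest known reaction type: Hosomi–Sakurai conjugate allylation of quinone methides and benzylic cations); 1,3-allylic strain holds H1 in the plane of the exocyclic C=C, so the silane attacks the face anti to the quaternary C10 and sets C9' as R.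

Step 13
Reactants: 24 methallyl compound
Product: 25 target, 5-[(1R)-1-[(1R,4R,4aS,6S,8aR)-4-hydroxy-6-(2-hydroxypropan-2-yl)-4,8a-dimethyldecahydronaphthalen-1-yl]-3-methylbutyl]-2,4,6-trihydroxybenzene-1,3-dicarbaldehyde
Conditions: H2 (1 atm), RhCl(PPh3)3 (10 mol%), benzene–EtOH (1:1), 20 °C
Reagents that add atoms: none
Why: Homogeneous hydrogenation with RhCl(PPh3)3 saturates the unhindered 1,1-disubstituted alkene and leaves the hydrogen-bonded aryl aldehydes, phenols and tertiary alcohols alone; no stereocentre is formed or disturbed.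

## Compound list

1 | (S)-(+)-carvone | CC1=CC[C@@H](CC1=O)C(C)=C | starting material
2 | (2S,5S)-2-methyl-5-(prop-1-en-2-yl)cyclohexan-1-one (trans-dihydrocarvone) | C[C@H]1CC[C@H](C(C)=C)CC1=O | intermediate
3 | (S)-1-phenylethylamine | C[C@H](N)c1ccccc1 | starting material
4 | pent-1-en-3-one (ethyl vinyl ketone) | CCC(=O)C=C | starting material
5 | N-[(S)-1-phenylethyl] ketimine of 2 (C2 epimerises through the enamine) | C[C@H]1CC[C@H](C(C)=C)CC1=N[C@@H](C)c1ccccc1 | intermediate
6 | N-[(S)-1-phenylethyl] imine of 7 (quaternary carbon R) | CCC(=O)CC[C@@]1(C)CC[C@H](C(C)=C)CC1=N[C@@H](C)c1ccccc1 | intermediate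
7 | (2R,5S)-2-methyl-2-(3-oxopentyl)-5-(prop-1-en-2-yl)cyclohexan-1-one | CCC(=O)CC[C@@]1(C)CC[C@H](C(C)=C)CC1=O | intermediate
8 | ent-α-cyperone, (4aR,7S) | CC1=C2C[C@@H](C(C)=C)CC[C@]2(C)CCC1=O | intermediate
9 | ent-eudesma-1,4,11-trien-3-one, (4aR,7S) | CC1=C2C[C@@H](C(C)=C)CC[C@]2(C)C=CC1=O | intermediate
10 | ent-1,2-epoxyeudesma-4,11-dien-3-one, oxirane oxygen anti to the C10 methyl | CC1=C2C[C@@H](C(C)=C)CC[C@]2(C)[C@@H]3O[C@@H]3C1=O | intermediate
11 | lithium alkoxide of ent-1-hydroxyeudesma-4,11-dien-3-one (1-O anti to the C10 methyl) | [Li+].[O-][C@@H]1CC(=O)C(C)=C2C[C@@H](C(C)=C)CC[C@]12C | intermediate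
12 | dilithium 1-alkoxide / C3–C4 enolate of the trans-fused 1-hydroxy-3-ketone | [Li+].[Li+].[O-][C@@H]1CC([O-])=C(C)[C@H]2C[C@@H](C(C)=C)CC[C@]12C | intermediate
13 | trans-fused ent-1-hydroxyeudesma-3,11-dien-3-yl trifluoromethanesulfonate (1-OH and H5 anti to the C10 methyl) | O[C@@H]1CC(OS(=O)(=O)C(F)(F)F)=C(C)[C@H]2C[C@@H](C(C)=C)CC[C@]12C | intermediate
14 | trans-fused ent-eudesma-3,11-dien-1-ol (1-OH axial, anti to the C10 methyl) | O[C@@H]1CC=C(C)[C@H]2C[C@@H](C(C)=C)CC[C@]12C | intermediate
15 | 3,12-bis(acetoxymercurio)-ent-eudesmane-1,4,11-triol (Hg at C3 anti, 4-OH syn to the C10 methyl; C11 epimers) | O[C@@H]1C[C@H]([Hg]OC(C)=O)[C@@](C)(O)[C@H]2C[C@@H](C(C)(O)C[Hg]OC(C)=O)CC[C@]12C | intermediate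
16 | ent-eudesmane-1,4,11-triol (1-OH axial anti, 4-OH axial syn to the C10 methyl) | O[C@@H]1CC[C@@](C)(O)[C@H]2C[C@@H](C(C)(C)O)CC[C@]12C | intermediate
17 | 4,11-dihydroxy-ent-eudesman-1-one | O=C1CC[C@@](C)(O)[C@H]2C[C@@H](C(C)(C)O)CC[C@]12C | intermediate
18 | 1-(methoxymethylidene)-ent-eudesmane-4,11-diol (E/Z mixture) | COC=C1CC[C@@](C)(O)[C@H]2C[C@@H](C(C)(C)O)CC[C@]12C | intermediate
19 | 4,11-dihydroxy-ent-eudesmane-1-carbaldehyde (formyl equatorial, H1 anti to the C10 methyl) | O=C[C@H]1CC[C@@](C)(O)[C@H]2C[C@@H](C(C)(C)O)CC[C@]12C | intermediate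
20 | 2,4,6-trihydroxybenzene-1,3-dicarbaldehyde | O=Cc1c(O)cc(O)c(C=O)c1O | starting material
21 | trimethyl(2-methylallyl)silane | CC(=C)C[Si](C)(C)C | starting material
22 | ortho-quinone methide from 19 and 20 (exocyclic C9'=C bond) | O=CC1=C(O)C(C=O)=C(O)C(=C[C@H]2CC[C@@](C)(O)[C@H]3C[C@@H](C(C)(C)O)CC[C@]23C)C1=O | intermediate
23 | 2-methyl-2-(trimethylsilylmethyl)chroman adduct (C9' R; epimers at the chroman O-bearing carbon) | C[Si](C)(C)CC1(C)C[C@H]([C@H]3CC[C@@](C)(O)[C@H]4C[C@@H](C(C)(C)O)CC[C@]34C)c2c(O)c(C=O)c(O)c(C=O)c2O1 | intermediate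
24 | (9'R)-methallyl compound | CC(=C)C[C@@H](c1c(O)c(C=O)c(O)c(C=O)c1O)[C@H]1CC[C@@](C)(O)[C@H]2C[C@@H](C(C)(C)O)CC[C@]12C | intermediate
25 | CNP0409870.6 | CC(C)C[C@@H](c1c(O)c(C=O)c(O)c(C=O)c1O)[C@H]1CC[C@@](C)(O)[C@H]2C[C@@H](C(C)(C)O)CC[C@]12C | target

## Step count and risks

Total step count: 13. Longest linear sequence: 13 steps (1 to 25).

The three steps most likely to fail:

1. The three-component union (step 12) is the riskiest. The hindered, α-branched aldehyde 19 may condense slowly. The quinone methide 22 can also escape by a [1,5]-hydrogen shift of H1 to an ortho-hydroxystyrene, which would erase C1. The facial selectivity is predicted, not proven.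
   The fallback sets out from 19 and returns at 25, making the two bonds one after the other on an O-methylated arene where no quinone carbonyl exists. 1,3,5-Trimethoxybenzene is lithiated (n-BuLi, TMEDA, THF, 0 °C) to 2,4,6-trimethoxyphenyllithium F1, which adds to 19 (4 equiv, −78 °C) to give the trimethoxyphenyl carbinol F2 (both C9' epimers). BF3·OEt2 and 21 (CH2Cl2, −78 °C) ionise F2 to the benzylic cation, which is allylated under the same 1,3-allylic strain control to the methallyl trimethyl ether F3. H2 over Pd/C gives the isobutyl trimethyl ether F4. NBS (2.1 equiv, MeCN, 0 °C) gives the dibromide F5. t-BuLi (7 equiv, THF, −78 °C) then DMF gives the dialdehyde trimethyl ether F6. NaSEt (DMF, 120 °C) removes the three O-methyl groups and gives 25.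

2. The one-pot reduction and triflation (step 6) may over-reduce, or PhNTf2 may also sulfonylate the C1 alkoxide.
   The fallback sets out from 10 and returns at 14 by a carbonyl transposition. N2H4·H2O with catalytic AcOH (MeOH, 0 → 20 °C) turns 10 into the epoxy hydrazone F7, which fragments with loss of N2 (Wharton transposition) to the 1-hydroxy-2,4-diene F8. MnO2 (CH2Cl2) oxidises it to the 2,4-dien-1-one F9. Li/NH3 (t-BuOH 1 equiv, −78 °C, NH4Cl quench) reduces F9 by 1,6-addition with protonation at C5 anti to the C10 methyl and kinetic α-protonation, giving the β,γ-unsaturated ketone F10. LiBH(sec-Bu)3 (THF, −78 °C) attacks C1 equatorially and gives the axial alcohol 14.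

3. The Wittig methoxymethylenation (step 10) acts on a ketone flanked by a quaternary carbon and may stall through enolisation.
   The fallback sets out from 17 and returns at 19 by reductive cyanation. TosMIC and KOt-Bu (DME–t-BuOH, 0 → 40 °C) convert the ketone into the nitrile F11 (equatorial after base equilibration). i-Bu2AlH (5 equiv, toluene, −78 °C) followed by dilute aq HCl hydrolyses the aldimine and gives 19.

## Further compounds

F1 | step 12 | 2,4,6-trimethoxyphenyllithium | [Li]c1c(OC)cc(OC)cc1OC
F2 | step 12 | trimethoxyphenyl carbinol (C9' epimers) | COc1cc(OC)c(C(O)[C@H]2CC[C@@](C)(O)[C@H]3C[C@@H](C(C)(C)O)CC[C@]23C)c(OC)c1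
F3 | step 12 | methallyl trimethyl ether (9'R) | CC(=C)C[C@@H](c1c(OC)cc(OC)cc1OC)[C@H]1CC[C@@](C)(O)[C@H]2C[C@@H](C(C)(C)O)CC[C@]12C
F4 | step 12 | isobutyl trimethyl ether (9'R) | CC(C)C[C@@H](c1c(OC)cc(OC)cc1OC)[C@H]1CC[C@@](C)(O)[C@H]2C[C@@H](C(C)(C)O)CC[C@]12C
F5 | step 12 | dibromide | CC(C)C[C@@H](c1c(OC)c(Br)c(OC)c(Br)c1OC)[C@H]1CC[C@@](C)(O)[C@H]2C[C@@H](C(C)(C)O)CC[C@]12C
F6 | step 12 | dialdehyde trimethyl ether | CC(C)C[C@@H](c1c(OC)c(C=O)c(OC)c(C=O)c1OC)[C@H]1CC[C@@](C)(O)[C@H]2C[C@@H](C(C)(C)O)CC[C@]12C
F7 | step 6 | epoxy hydrazone of 10 | CC1=C2C[C@@H](C(C)=C)CC[C@]2(C)[C@@H]3O[C@@H]3C1=NN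
F8 | step 6 | ent-eudesma-2,4,11-trien-1-ol (1-OH anti to the C10 methyl) | O[C@@H]1C=CC(C)=C2C[C@@H](C(C)=C)CC[C@]12C
F9 | step 6 | ent-eudesma-2,4,11-trien-1-one | O=C1C=CC(C)=C2C[C@@H](C(C)=C)CC[C@]12C
F10 | step 6 | trans-fused ent-eudesma-3,11-dien-1-one | O=C1CC=C(C)[C@H]2C[C@@H](C(C)=C)CC[C@]12C
F11 | step 10 | 4,11-dihydroxy-ent-eudesmane-1-carbonitrile (cyano equatorial) | N#C[C@H]1CC[C@@](C)(O)[C@H]2C[C@@H](C(C)(C)O)CC[C@]12C
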